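## Structural features

Sophonorol F is a 3-hydroxyisoflavanone: a chroman-4-one (benzo ring A fused to pyranone ring C through C4a and C8a) whose C3 carries both a hydroxyl group and aryl ring B. C3 is the only stereocentre; it is fully substituted, (S)-configured, and lies between the C2 methylene and the C4 ketone, so no neighbouring stereocentre can relay to it and it cannot be corrected by epimerisation. Ring A carries 5-OH (hydrogen-bonded to C4=O), 7-OMe and an 8-prenyl group; ring B carries 2'-OMe, 3'-prenyl and 4'-OH, so five oxygen atoms on two rings have to be told apart. The fragile parts are the two trisubstituted prenyl alkenes (acid closes them onto a neighbouring free phenol; electrophilic halogen, strong oxidants and hydrogenation attack them), the tertiary α-ketol (α-ketol rearrangement in strong base or with Lewis acids) and the electron-rich phenols. The real difficulty is the (S)-carbinol at C3, which bears a crowded ortho-substituted aryl group and must be made without any stereochemical help from the rest of the molecule. The key step exploits two facts: O1–C2 is an aryl oxygen bearing one carbon, and C3(OH)–C4(=O) is an α-ketol. C2 can therefore be the carbon of a C8a methoxy group on ring A, and C3 and C4 the two carbons of a diaryl 1,2-diketone. The C2–C3 bond, ring C and the carbinol then arise together when the C3 carbonyl oxygen takes a hydrogen atom from that methoxy group.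

## Logic of the disconnections

**20 from 19.** The two ester C(=O)–O bonds on O5 and O4' are cut. Both phenols must stay masked up to this point: a free 5-OH would hydrogen-bond to C4=O and drain the excited state of the key step, and a free 4'-OH would be methylated together with the 2'-oxygen. The gain is a last step that only adds hydrogen. The demand is a base mild enough to leave the tertiary α-ketol alone.

**19 from 17.** The 2'-O–CH3 bond is cut and the oxygen goes back to its silyl ether. In 17 this oxygen cannot be a methyl ether, because a ring B methoxy group would compete as hydrogen donor in the key step. The gain is that rings A and B become distinguishable in the photoreaction. The demand is that fluoride frees only this phenoxide and that it alone is methylated, which is why the other two phenols are still esters in 19.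

**17 from 16.** The C2–C3 bond is cut; C3 returns to a carbonyl carbon and C2 to the carbon of the C8a methoxy group. This single cut opens ring C and removes the only stereocentre, leaving an open-chain 1,2-diketone. The demand on the forward step is heavy: the C3 oxygen and not the C4 oxygen must abstract, only the C8a methoxy group may donate, and one face of C3 must be chosen.

**16 from 15.** The two C=O bonds at C3 and C4 are removed, leaving the C3≡C4 triple bond. An alkyne is the oxidation level a cross-coupling delivers. It also avoids alkoxide or carbanion intermediates next to the ortho silyl ether and ortho ester, which a benzoin-type union would create and which invite silyl and acyl migration. The demand is an oxidant that takes the alkyne and spares two trisubstituted alkenes.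

**15 from 8 and 14.** The C4a–C4 aryl–alkynyl bond is cut. The molecule falls into two fragments of equal size, each already carrying its prenyl group and its final protecting groups, so the route is convergent. The demand is oxidative addition at an iodide with two ortho substituents.

**8 from 7, 7 from 6.** The O5–acyl bond and then the C4a–I bond are cut. 6 is mirror-symmetric, so its two open ring positions are identical and iodination has only one possible product. The demand is that the arene is iodinated faster than the prenyl alkene, and only once.

**6 from 5, 5 from 2 and 3 (through 4), 2 from 1.** The C8–prenyl bond is cut and traced to a lithiation between the two methoxy groups. 1 already holds both methyl ethers of ring A and one free hydroxyl, so the three oxygens of ring A never need to be differentiated; a resorcinol with two free hydroxyls would need that. The demand is a protecting group on the hydroxyl of 1 that does not direct lithiation to its own neighbours, hence a bulky silyl ether, removed again on the way to 6.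

**14 from 12 (through 13).** The terminal alkyne carbon (the later C3) is cut from the former aldehyde carbon. The aldehyde is what allows the two ring B hydroxyls to be told apart, so it is kept until both are protected. The demand is a one-carbon homologation free of alkoxide bases and alkyllithiums.

**12 from 11, 11 from 10.** The O2'–Si bond and then the O4'–acyl bond are cut. In 10 the 2-hydroxyl is chelated to the aldehyde and the 4-hydroxyl is not, which fixes the order: acylate first, silylate second.

**10 from 9 and 3.** The C3'–prenyl bond is cut at the carbon between the two hydroxyls, the most nucleophilic carbon of the phenoxide of 9. This is one step from two commercial compounds. The demand is C- over O-alkylation and C3 over C5.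

## Other disconnections considered

**Alternative 1:** The cut frees C3 from its hydroxyl oxygen and from C2, while ring C stays open.
- Forward key step: diazoketone A2 (the 2-diazo-1,2-diarylethanone of rings A and B, with 5- and 4'-MOM ethers, 2'-OMe and an 8a-silyl ether) would be decomposed by Rh2(OAc)4. Water adds to the rhodium carbenoid to give an oxonium ylide, and a chiral phosphoric acid guides its attack on formaldehyde. C3–O, C2–C3 and the C3 stereocentre would arise together in seco-diol A1.
- In its favour: it is a ground-state catalytic step of a known kind, the stereocentre is set by an established mode of control (acid-bound enol equivalent attacking a bound electrophile), C2 comes from the cheapest one-carbon unit, and no light is needed.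
- Against it here: no ring closes. A1 would still need desilylation at O8a and an etherification that distinguishes the primary from the tertiary alcohol before it reaches A5, and then acidic removal of two MOM groups beside prenyl groups. The carbenoid carbon sits between an ortho-methoxy aryl ring and a twisted aroyl group with two ortho substituents, and the 1,2-hydrogen shift of the ylide (net O–H insertion) and Wolff rearrangement compete with capture. Ring A needs three different oxygen substituents (silyl, MOM, methyl), which the symmetric 1 of the chosen plan avoids.
- Comparison: on the mechanism of stereocontrol this alternative is the better founded, since the chosen photocyclisation has no proven source of enantioselectivity. On structure it achieves less per step (two bonds and the stereocentre but no ring, against one bond, the ring and the stereocentre). On step economy it is longer by the ring closure and the extra protecting-group work on ring A, while making A2 should cost about as much as making 16.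

**Alternative 2:** The two aryl–prenyl bonds (at C8 and at C3') are cut, with the hydroxychromanone core already complete.
- Forward key step: bis-ether A4 (the (S)-core with a 5-O-prenyl ether, a 2'-O-(1,1-dimethylallyl) ether, 7-OMe and a 4'-pivalate) would be heated with Eu(fod)3. The 5-O-prenyl group would move by ortho-Claisen shift to C6 and on by Cope shift to C8; the 2'-O-allyl group would move by ortho-Claisen shift with inversion to C3', giving A3.
- In its favour: both prenyl groups stay out of all earlier chemistry, and A3 emerges with 5-OH already free.
- Against it here: it does not address ring C or C3, so A4 must still come from one of the other key steps. C6 bears a hydrogen, so re-aromatisation at C6 before the Cope shift competes with delivery to C8. A tertiary α-ketol is heated with a Lewis acid. The tertiary allyl ether on the crowded 2'-oxygen costs two steps (propargylation, partial hydrogenation), and afterwards the 2'-OH must be methylated beside the free 5-OH and the tertiary alcohol.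
- Comparison: it is better than the chosen plan on one point, namely that the alkenes that endanger steps 4, 11 and 12 would not be present. It is equal in ending with a base-labile pivalate. It is worse on structure (no ring, no stereocentre, a second key step needed) and on step economy (two O-allylations, a partial hydrogenation, the rearrangement and a selective methylation replace two one-step prenylations).

**Alternative 3:** The C3–C4 bond is cut.
- Forward key step: keto aldehyde A6 (ring A aldehyde with 5-OMOM, 7-OMe, 8-prenyl and an O8a–CH2–C(=O)–ring B tether) would be treated with a chiral triazolium carbene. The carbene turns the aldehyde carbon into an acyl-anion equivalent that adds to the tethered aryl ketone, closing ring C (6-exo-trig) and setting C3, to give A5.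
- In its favour: this reaction type is known for 3-substituted 3-hydroxychroman-4-ones, the 2'-OMe group can be in place from the start, and it is a ground-state process.
- Against it here: the aldehyde lies between two ortho oxygen substituents and the ketone is hindered by 2'-OMe with the 3'-prenyl group behind it. The α-aryloxy ketone is enolisable, so intramolecular aldol condensation onto the aldehyde competes. Ring A needs a free O8a–H beside the prenyl group, a protected O5 and OMe at C7, which is three different oxygens. Ring B needs an α-haloketone made in the presence of a prenyl alkene, and the MOM groups come off in acid at the end.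
- Comparison: on mechanism and stereocontrol this alternative is clearly the better founded. On structure it is the equal of the chosen plan (same ring, one bond, same stereocentre). On step economy it is about equal: it saves the silyl-to-methyl exchange after the key step but pays for the differentiation of ring A and the haloketone. It is therefore kept, with the protecting groups of the main route, as the fallback for step 12.

Key step: step 12

Remark: "prenyl" means 3-methylbut-2-en-1-yl; atom labels (O1, C2, C3, C4, C4a, C5–C8, C8a, primed for ring B) follow isoflavanone numbering and are also used for open-chain precursors.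
Remark: 16 and 17 are isomers (C42H60O9Si); the C3 descriptor is S in 17, 18, 19 and 20 because the priorities OH > C4 > C2 > C1' do not change.
Assumption: the sense of induction by the chiral phosphoric acid in step 12 cannot be predicted; the acid is defined as the enantiomer that turns out to favour the (3S) product.

## Route

Step 1
Reactants: 1 3,5-dimethoxyphenol
Product: 2 (3,5-dimethoxyphenoxy)triisopropylsilane
Conditions: i-Pr3SiCl, imidazole, DMF, 25 °C
Reagents that add atoms: chlorotriisopropylsilane CC(C)[Si](Cl)(C(C)C)C(C)C
Why: Standard imidazole-promoted silylation of a phenol; the bulky triisopropylsilyl ether is chosen because it does not direct metalation to its own ortho positions.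

Step 2
Reactants: 2 (3,5-dimethoxyphenoxy)triisopropylsilane; 3 prenyl bromide (1-bromo-3-methylbut-2-ene)
Product: 5 [3,5-dimethoxy-4-(3-methylbut-2-en-1-yl)phenoxy]triisopropylsilane, via aryllithium 4 (not isolated)
Conditions: n-BuLi, THF, 0 °C to 25 °C; then 3, −78 °C to 25 °C
Reagents that add atoms: none
Why: Directed ortho-metalation: the position between the two methoxy groups is doubly activated and the silyl ether shields its own neighbours, so only 4 should form. The aryllithium is then alkylated by 3 at the primary carbon (SN2), attack at the tertiary allyl terminus being disfavoured for this hindered nucleophile.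

Step 3
Reactants: 5 [3,5-dimethoxy-4-(3-methylbut-2-en-1-yl)phenoxy]triisopropylsilane
Product: 6 3,5-dimethoxy-4-(3-methylbut-2-en-1-yl)phenol
Conditions: Bu4NF, AcOH, THF, 25 °C
Reagents that add atoms: none
Why: Fluoride cleavage of the aryl silyl ether; buffering with acetic acid delivers the neutral phenol directly.

Step 4
Reactants: 6 3,5-dimethoxy-4-(3-methylbut-2-en-1-yl)phenol
Product: 7 2-iodo-3,5-dimethoxy-4-(3-methylbut-2-en-1-yl)phenol
Conditions: I2 (1.0 equiv), NaHCO3, THF–H2O, 0 °C
Reagents that add atoms: iodine II
Why: Electrophilic aromatic iodination of a phloroglucinol-type phenoxide should be far faster than reversible iodonium formation at the prenyl alkene, which has no free hydroxyl neighbour to trap it. The two open positions are equivalent by symmetry, and one equivalent of iodine limits a second iodination.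

Step 5
Reactants: 7 2-iodo-3,5-dimethoxy-4-(3-methylbut-2-en-1-yl)phenol
Product: 8 2-iodo-3,5-dimethoxy-4-(3-methylbut-2-en-1-yl)phenyl pivalate
Conditions: t-BuCOCl, Et3N, DMAP (cat.), CH2Cl2, 0 °C to 25 °C
Reagents that add atoms: pivaloyl chloride CC(C)(C)C(=O)Cl
Why: DMAP-catalysed acylation of the phenol; the pivalate has no hydrogen that the excited diketone can reach and resists the amine base of the coupling.

Step 6
Reactants: 9 2,4-dihydroxybenzaldehyde; 3 prenyl bromide
Product: 10 2,4-dihydroxy-3-(3-methylbut-2-en-1-yl)benzaldehyde
Conditions: KOH (aq), H2O, 0 °C to 25 °C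
Reagents that add atoms: none
Why: C-Alkylation of a resorcinol-type phenoxide in water, where hydrogen bonding to oxygen steers the ambident anion to carbon and the position between the two oxygens is the most nucleophilic. O-Prenyl and 5-prenyl isomers are expected as by-products and are to be removed by chromatography.

Step 7
Reactants: 10 2,4-dihydroxy-3-(3-methylbut-2-en-1-yl)benzaldehyde
Product: 11 4-formyl-3-hydroxy-2-(3-methylbut-2-en-1-yl)phenyl pivalate
Conditions: t-BuCOCl (1.0 equiv), Et3N, CH2Cl2, −20 °C to 0 °C
Reagents that add atoms: pivaloyl chloride CC(C)(C)C(=O)Cl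
Why: Selective acylation: the 2-hydroxyl is tied up in a hydrogen bond to the formyl group, so the 4-hydroxyl should react first with one equivalent of acyl chloride.

Step 8
Reactants: 11 4-formyl-3-hydroxy-2-(3-methylbut-2-en-1-yl)phenyl pivalate
Product: 12 3-[(tert-butyldimethylsilyl)oxy]-4-formyl-2-(3-methylbut-2-en-1-yl)phenyl pivalate
Conditions: t-BuMe2SiOTf, 2,6-lutidine, CH2Cl2, 0 °C
Reagents that add atoms: tert-butyldimethylsilyl trifluoromethanesulfonate CC(C)(C)[Si](C)(C)OS(=O)(=O)C(F)(F)F
Why: Silylation of the hindered, chelated phenol needs the silyl triflate; 2,6-lutidine is non-nucleophilic and leaves the pivalate and the aldehyde alone.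

Step 9
Reactants: 12 3-[(tert-butyldimethylsilyl)oxy]-4-formyl-2-(3-methylbut-2-en-1-yl)phenyl pivalate
Product: 14 3-[(tert-butyldimethylsilyl)oxy]-4-ethynyl-2-(3-methylbut-2-en-1-yl)phenyl pivalate, via lithium alkoxide adduct 13 (not isolated)
Conditions: Me3SiCHN2, LiN(i-Pr)2, THF, −78 °C; then 12, −78 °C to 0 °C; H2O
Reagents that add atoms: (trimethylsilyl)diazomethane C[Si](C)(C)C=[N+]=[N-]
Why: Colvin rearrangement: lithiated (trimethylsilyl)diazomethane adds to the aldehyde, Peterson-type loss of lithium trimethylsilanolate gives a diazoalkene, and loss of N2 with 1,2-hydrogen shift gives the alkyne. No methoxide or alkyllithium is present, so the aryl pivalate and the aryl silyl ether should survive at low temperature.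

Step 10
Reactants: 8 2-iodo-3,5-dimethoxy-4-(3-methylbut-2-en-1-yl)phenyl pivalate; 14 3-[(tert-butyldimethylsilyl)oxy]-4-ethynyl-2-(3-methylbut-2-en-1-yl)phenyl pivalate
Product: 15 2-{[2-[(tert-butyldimethylsilyl)oxy]-3-(3-methylbut-2-en-1-yl)-4-(pivaloyloxy)phenyl]ethynyl}-3,5-dimethoxy-4-(3-methylbut-2-en-1-yl)phenyl pivalate
Conditions: PdCl2(PPh3)2 (5 mol%), CuI (10 mol%), Et3N, DMF, 50 °C, degassed
Reagents that add atoms: none
Why: Sonogashira coupling; the two ortho substituents slow oxidative addition to zerovalent palladium, but an aryl iodide should still couple at 50 °C. Degassing suppresses Glaser dimerisation of 14.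

Step 11
Reactants: 15 the diarylalkyne of step 10
Product: 16 1-[2,4-dimethoxy-3-(3-methylbut-2-en-1-yl)-6-(pivaloyloxy)phenyl]-2-[2-[(tert-butyldimethylsilyl)oxy]-3-(3-methylbut-2-en-1-yl)-4-(pivaloyloxy)phenyl]ethane-1,2-dione
Conditions: PdCl2 (10 mol%), DMSO, 120 °C
Reagents that add atoms: dimethyl sulfoxide CS(C)=O
Why: Palladium-catalysed oxidation of a diarylalkyne by DMSO (two oxygen transfers from sulfoxide to the alkyne bound to divalent palladium). The trisubstituted prenyl alkenes bind divalent palladium far more weakly than the alkyne, and no water is present for a Wacker process.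

Step 12
Reactants: 16 the 1,2-diketone of step 11
Product: 17 (3S)-3-[2-[(tert-butyldimethylsilyl)oxy]-3-(3-methylbut-2-en-1-yl)-4-(pivaloyloxy)phenyl]-3-hydroxy-7-methoxy-8-(3-methylbut-2-en-1-yl)-4-oxochroman-5-yl pivalate
Conditions: hν (blue LED, 440 nm), 3,3'-bis[3,5-bis(trifluoromethyl)phenyl]-1,1'-binaphthyl-2,2'-diyl hydrogen phosphate (50 mol%, enantiomer giving the (3S)-carbinol), PhCF3 (2 mM), argon, −20 °C; then preparative SFC on a chiral stationary phase
Reagents that add atoms: none
Why: Proposed new method: blue light excites only the n,π* band of the 1,2-diketone, and after intersystem crossing the triplet's C3 oxygen is expected to abstract a hydrogen from the C8a methoxy group through an eight-membered transition state (1,7-shift), giving a triplet 1,6-biradical (O1–CH2 radical and C3 ketyl conjugated with C4=O) that crosses to the singlet and couples C2 with C3. The closest known reaction type is the Norrish–Yang photocyclisation of 1-(ortho-alkylaryl)-1,2-diketones to 2-hydroxyindan-1-ones, where the remote carbonyl abstracts and a 1,5-biradical closes; a methoxy donor and a tether one atom longer have not been shown, the nearest alkoxy case being δ-abstraction in ortho-alkoxyaryl monoketones, which gives 3-hydroxy-2,3-dihydrobenzofurans. Ring C closes by recombination of the 1,6-biradical to a six-membered ring (Yang cyclisation), not by a polar exo or endo attack. The C3 stereocentre is set in that coupling: the two faces of the ketyl correspond to the two senses of twist of ring A about C4a–C4, and the chiral phosphoric acid, hydrogen-bonded to C4=O before the hydrogen shift and also to the new C3–OH after it, is meant to favour one twist. A chelating metal Lewis acid is deliberately not used, because binding both carbonyl oxygens would tie up the n orbital that has to abstract; the induction by the acid is unproven, so the chiral phase removes whatever (3R) isomer forms. The step needs remote (C3=O) over proximal (C4=O) abstraction, which would end in a 3-aroyl-3-hydroxydihydrobenzofuran; this rests on the diketone analogy and on ring A being held perpendicular to the dione by its two ortho substituents, with the C8a methoxy group pushed out of plane by the C8 prenyl group. It also needs the C8a methoxy group to be the only donor: the 2'-oxygen carries a silyl group (no C–H next to oxygen), both pivalates offer only unactivated methyl C–H, the acid has no benzylic C–H, and the prenyl CH2 groups are meta to the acyl carbons and cannot reach either oxygen. High dilution and exclusion of O2 limit quenching of the triplet by prenyl alkenes of a second molecule and photo-oxidation, and the product α-ketol does not absorb at 440 nm.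

Step 13
Reactants: 17 the (3S)-photoproduct of step 12
Product: 19 (3S)-3-hydroxy-7-methoxy-3-[2-methoxy-3-(3-methylbut-2-en-1-yl)-4-(pivaloyloxy)phenyl]-8-(3-methylbut-2-en-1-yl)-4-oxochroman-5-yl pivalate, via caesium phenoxide 18 (not isolated)
Conditions: CsF, MeI, DMF, 0 °C to 25 °C
Reagents that add atoms: iodomethane CI
Why: Fluoride removes the aryl silyl ether and the caesium phenoxide is methylated in the same flask (Williamson ether synthesis). CsF does not deprotonate the tertiary alcohol and the pivalates keep the other two phenols masked, so only the 2'-oxygen should be methylated; C3 is not touched.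

Step 14
Reactants: 19 the 2'-methyl ether bis-pivalate of step 13
Product: 20 sophonorol F, (3S)-3,5-dihydroxy-3-[4-hydroxy-2-methoxy-3-(3-methylbut-2-en-1-yl)phenyl]-7-methoxy-8-(3-methylbut-2-en-1-yl)chroman-4-one
Conditions: K2CO3, MeOH, 25 °C, argon; aq NH4Cl
Reagents that add atoms: none
Why: Methanolysis (transesterification) of the two aryl pivalates under mild carbonate. C3 has no α-hydrogen and cannot epimerise, and room temperature should avoid α-ketol rearrangement.

## Compound list

1 | 3,5-dimethoxyphenol | COc1cc(O)cc(OC)c1 | starting material
2 | (3,5-dimethoxyphenoxy)triisopropylsilane | COc1cc(O[Si](C(C)C)(C(C)C)C(C)C)cc(OC)c1 | intermediate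
3 | prenyl bromide (1-bromo-3-methylbut-2-ene) | CC(C)=CCBr | starting material
4 | [2,6-dimethoxy-4-(triisopropylsilyloxy)phenyl]lithium | [Li]c1c(OC)cc(O[Si](C(C)C)(C(C)C)C(C)C)cc1OC | intermediate
5 | [3,5-dimethoxy-4-(3-methylbut-2-en-1-yl)phenoxy]triisopropylsilane | COc1cc(O[Si](C(C)C)(C(C)C)C(C)C)cc(OC)c1CC=C(C)C | intermediate
6 | 3,5-dimethoxy-4-(3-methylbut-2-en-1-yl)phenol | COc1cc(O)cc(OC)c1CC=C(C)C | intermediate
7 | 2-iodo-3,5-dimethoxy-4-(3-methylbut-2-en-1-yl)phenol | COc1cc(O)c(I)c(OC)c1CC=C(C)C | intermediate
8 | 2-iodo-3,5-dimethoxy-4-(3-methylbut-2-en-1-yl)phenyl pivalate | COc1cc(OC(=O)C(C)(C)C)c(I)c(OC)c1CC=C(C)C | intermediate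
9 | 2,4-dihydroxybenzaldehyde | O=Cc1ccc(O)cc1O | starting material
10 | 2,4-dihydroxy-3-(3-methylbut-2-en-1-yl)benzaldehyde | O=Cc1ccc(O)c(CC=C(C)C)c1O | intermediate
11 | 4-formyl-3-hydroxy-2-(3-methylbut-2-en-1-yl)phenyl pivalate | O=Cc1ccc(OC(=O)C(C)(C)C)c(CC=C(C)C)c1O | intermediate
12 | 3-[(tert-butyldimethylsilyl)oxy]-4-formyl-2-(3-methylbut-2-en-1-yl)phenyl pivalate | O=Cc1ccc(OC(=O)C(C)(C)C)c(CC=C(C)C)c1O[Si](C)(C)C(C)(C)C | intermediate
13 | lithium 1-aryl-2-diazo-2-(trimethylsilyl)ethanolate (racemic adduct of 12 with lithiated (trimethylsilyl)diazomethane) | [Li]OC(c1ccc(OC(=O)C(C)(C)C)c(CC=C(C)C)c1O[Si](C)(C)C(C)(C)C)C(=[N+]=[N-])[Si](C)(C)C | intermediate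
14 | 3-[(tert-butyldimethylsilyl)oxy]-4-ethynyl-2-(3-methylbut-2-en-1-yl)phenyl pivalate | C#Cc1ccc(OC(=O)C(C)(C)C)c(CC=C(C)C)c1O[Si](C)(C)C(C)(C)C | intermediate
15 | diarylalkyne of rings A and B (8a-OMe, 5- and 4'-pivalates, 2'-silyl ether) | COc1cc(OC(=O)C(C)(C)C)c(C#Cc2ccc(OC(=O)C(C)(C)C)c(CC=C(C)C)c2O[Si](C)(C)C(C)(C)C)c(OC)c1CC=C(C)C | intermediate
16 | 1,2-diketone (benzil) of rings A and B (8a-OMe, 5- and 4'-pivalates, 2'-silyl ether) | COc1cc(OC(=O)C(C)(C)C)c(C(=O)C(=O)c2ccc(OC(=O)C(C)(C)C)c(CC=C(C)C)c2O[Si](C)(C)C(C)(C)C)c(OC)c1CC=C(C)C | intermediate
17 | (3S)-3-hydroxyisoflavanone with 5- and 4'-pivalates and 2'-tert-butyldimethylsilyl ether | COc1cc(OC(=O)C(C)(C)C)c2c(c1CC=C(C)C)OC[C@@](O)(c1ccc(OC(=O)C(C)(C)C)c(CC=C(C)C)c1O[Si](C)(C)C(C)(C)C)C2=O | intermediate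
18 | caesium 2'-phenoxide of the (3S)-5,4'-bis-pivalate | COc1cc(OC(=O)C(C)(C)C)c2c(c1CC=C(C)C)OC[C@@](O)(c1ccc(OC(=O)C(C)(C)C)c(CC=C(C)C)c1[O-])C2=O.[Cs+] | intermediate
19 | (3S)-5,4'-di-O-pivaloyl sophonorol F | COc1cc(OC(=O)C(C)(C)C)c2c(c1CC=C(C)C)OC[C@@](O)(c1ccc(OC(=O)C(C)(C)C)c(CC=C(C)C)c1OC)C2=O | intermediate
20 | sophonorol F, (3S) | COc1cc(O)c2c(c1CC=C(C)C)OC[C@@](O)(c1ccc(O)c(CC=C(C)C)c1OC)C2=O | target

## Step count and least certain steps

Total: 14 steps. Longest linear sequence: 10 steps (steps 1–5 and 10–14, from 1); the ring B branch from 9 is 9 steps (steps 6–9 and 10–14).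

**Step 12 (marked as a new method).**
- What may go wrong: hydrogen abstraction by the proximal C4 oxygen followed by five-membered closure; return of the hydrogen atom so that little is converted; quenching of the triplet by prenyl alkenes. The most likely failure is poor facial selectivity, because the acid binds a hindered diketone only weakly, so that half of the material is lost on the chiral phase.
- Fallback (known chemistry): the carbene-catalysed intramolecular aldehyde–ketone benzoin reaction, which is established for 3-substituted 3-hydroxychroman-4-ones. It sets out from 6 and 14 and comes back to the route at 17.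
  - Ring A part: ortho-formylation of 6 (MgCl2, Et3N, paraformaldehyde, MeCN, 80 °C) would give 6-hydroxy-2,4-dimethoxy-3-prenylbenzaldehyde F1, and pivaloylation its pivalate F2. MgI2·OEt2 would then cleave only the methyl ether chelated to the formyl group (the one beside the prenyl group), giving phenol F3.
  - Ring B part: hydration of 14 ((Ph3P)AuNTf2, wet dioxane) would give methyl ketone F4. Its trimethylsilyl enol ether F5 (Me3SiOTf, Et3N) would be brominated with N-bromosuccinimide at −78 °C to bromoketone F6, the enol ether reacting before the prenyl alkene.
  - Union and closure: alkylation of F3 with F6 (K2CO3, acetone) would give keto aldehyde F7, and an aminoindanol-derived chiral triazolium salt with Et3N would close it to 17.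

**Step 11.**
- What may go wrong: divalent palladium activates the triple bond toward attack by the neighbouring silyloxy or pivaloyloxy oxygen (cyclisation with loss of the protecting group), it coordinates to the prenyl alkenes with double-bond migration, and the aryl silyl ether may be lost thermally in DMSO at 120 °C.
- Fallback: palladium and sulfoxide chemistry is left altogether. It sets out from 15 and comes back at 16 with no new compound. A monovalent gold catalyst, (Ph3P)AuNTf2, with 2,6-dichloropyridine N-oxide in 1,2-dichloroethane at 25 °C would transfer two oxygen atoms through an α-oxo gold carbene, a known route from diarylalkynes to 1,2-diketones that works at room temperature, where neither the alkenes nor the silyl ether are stressed.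

**Step 9.**
- What may go wrong: migration of the silyl group from the phenolic oxygen to the alkoxide of 13, which would stop the Peterson-type elimination, or attack of the lithiated diazomethane on the pivalate.
- Fallback: a route without any alkoxide, setting out from 12 and coming back at 14. Dibromo-olefination (CBr4, PPh3, CH2Cl2, 0 °C) would give the 1,1-dibromoalkene F8. Inverse addition to n-BuLi (2 equiv) at −78 °C would give, by bromine–lithium exchange and Fritsch–Buttenberg–Wiechell rearrangement, the lithium acetylide F9, protonated on work-up to 14 (Corey–Fuchs sequence).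

**Step 6.**
- What may go wrong: O-alkylation, alkylation at C5 and double alkylation, so that little of the C3 isomer is obtained.
- Fallback: the prenyl group is delivered by sigmatropic shift instead of intermolecular alkylation, setting out from 9 and coming back at 10. Alkylation of the unchelated 4-hydroxyl with 3-chloro-3-methylbut-1-yne (K2CO3, KI, CuI, acetone) would give the propargyl ether F10. Partial hydrogenation over Pd/CaCO3 poisoned with Pb(OAc)2 (quinoline) would give the 1,1-dimethylallyl ether F11. Heating (N,N-diethylaniline, 130 °C) should move the allyl group by ortho-Claisen rearrangement, with inversion, to the carbon between the two oxygens.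

**Step 4.**
- What may go wrong: attack of iodine on the prenyl alkene with participation of a neighbouring methoxy oxygen, or a second iodination at the other equivalent position.
- Fallback: the iodine is introduced through an aryllithium instead of by electrophilic substitution, setting out from 6 and coming back at 7. The MOM ether F12 (MOMCl, i-Pr2NEt) would be lithiated by n-BuLi at −20 °C between the acetal oxygen and a methoxy group (the two such positions are equivalent) to give aryllithium F13. This would be quenched with I2 at −78 °C to iodide F14, and the acetal removed by methanolysis (0.1 M HCl in MeOH, 25 °C); no free hydroxyl sits beside the prenyl group, so no ring can close.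

## Further compounds

F1 | step 12 | 6-hydroxy-2,4-dimethoxy-3-(3-methylbut-2-en-1-yl)benzaldehyde | COc1cc(O)c(C=O)c(OC)c1CC=C(C)C
F2 | step 12 | 2-formyl-3,5-dimethoxy-4-(3-methylbut-2-en-1-yl)phenyl pivalate | COc1cc(OC(=O)C(C)(C)C)c(C=O)c(OC)c1CC=C(C)C
F3 | step 12 | 2-formyl-3-hydroxy-5-methoxy-4-(3-methylbut-2-en-1-yl)phenyl pivalate | COc1cc(OC(=O)C(C)(C)C)c(C=O)c(O)c1CC=C(C)C
F4 | step 12 | 4-acetyl-3-[(tert-butyldimethylsilyl)oxy]-2-(3-methylbut-2-en-1-yl)phenyl pivalate | CC(=O)c1ccc(OC(=O)C(C)(C)C)c(CC=C(C)C)c1O[Si](C)(C)C(C)(C)C
F5 | step 12 | 3-[(tert-butyldimethylsilyl)oxy]-2-(3-methylbut-2-en-1-yl)-4-[1-(trimethylsilyloxy)vinyl]phenyl pivalate | C=C(O[Si](C)(C)C)c1ccc(OC(=O)C(C)(C)C)c(CC=C(C)C)c1O[Si](C)(C)C(C)(C)C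
F6 | step 12 | 4-(bromoacetyl)-3-[(tert-butyldimethylsilyl)oxy]-2-(3-methylbut-2-en-1-yl)phenyl pivalate | BrCC(=O)c1ccc(OC(=O)C(C)(C)C)c(CC=C(C)C)c1O[Si](C)(C)C(C)(C)C
F7 | step 12 | keto aldehyde: 2-formyl-5-methoxy-4-(3-methylbut-2-en-1-yl)-3-{2-oxo-2-[2-[(tert-butyldimethylsilyl)oxy]-3-(3-methylbut-2-en-1-yl)-4-(pivaloyloxy)phenyl]ethoxy}phenyl pivalate | COc1cc(OC(=O)C(C)(C)C)c(C=O)c(OCC(=O)c2ccc(OC(=O)C(C)(C)C)c(CC=C(C)C)c2O[Si](C)(C)C(C)(C)C)c1CC=C(C)C
F0 | step 11 | none | none
F8 | step 9 | 3-[(tert-butyldimethylsilyl)oxy]-4-(2,2-dibromovinyl)-2-(3-methylbut-2-en-1-yl)phenyl pivalate | BrC(Br)=Cc1ccc(OC(=O)C(C)(C)C)c(CC=C(C)C)c1O[Si](C)(C)C(C)(C)C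
F9 | step 9 | lithium acetylide of 14 | [Li]C#Cc1ccc(OC(=O)C(C)(C)C)c(CC=C(C)C)c1O[Si](C)(C)C(C)(C)C
F10 | step 6 | 2-hydroxy-4-[(2-methylbut-3-yn-2-yl)oxy]benzaldehyde | O=Cc1ccc(OC(C)(C)C#C)cc1O
F11 | step 6 | 2-hydroxy-4-[(2-methylbut-3-en-2-yl)oxy]benzaldehyde | O=Cc1ccc(OC(C)(C)C=C)cc1O
F12 | step 4 | 1,3-dimethoxy-5-(methoxymethoxy)-2-(3-methylbut-2-en-1-yl)benzene | COCOc1cc(OC)c(CC=C(C)C)c(OC)c1
F13 | step 4 | [2,4-dimethoxy-6-(methoxymethoxy)-3-(3-methylbut-2-en-1-yl)phenyl]lithium | [Li]c1c(OCOC)cc(OC)c(CC=C(C)C)c1OC
F14 | step 4 | 1-iodo-2,4-dimethoxy-6-(methoxymethoxy)-3-(3-methylbut-2-en-1-yl)benzene | COCOc1cc(OC)c(CC=C(C)C)c(OC)c1I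
A1 | alternative 1 | (S)-α-hydroxy-α-(hydroxymethyl) deoxybenzoin (seco-chromanone diol; 5,4'-bis-MOM, 8a-silyl ether) | COc1cc(OCOC)c(C(=O)[C@@](O)(CO)c2ccc(OCOC)c(CC=C(C)C)c2OC)c(O[Si](C)(C)C(C)(C)C)c1CC=C(C)C
A2 | alternative 1 | 2-diazo-1,2-diarylethanone of rings A and B (5,4'-bis-MOM, 2'-OMe, 8a-silyl ether) | COc1cc(OCOC)c(C(=O)C(=[N+]=[N-])c2ccc(OCOC)c(CC=C(C)C)c2OC)c(O[Si](C)(C)C(C)(C)C)c1CC=C(C)C
A3 | alternative 2 | (S)-2'-O-demethyl-4'-O-pivaloyl sophonorol F | COc1cc(O)c2c(c1CC=C(C)C)OC[C@@](O)(c1ccc(OC(=O)C(C)(C)C)c(CC=C(C)C)c1O)C2=O
A4 | alternative 2 | (3S)-3-hydroxy-7-methoxy-5-(prenyloxy)-3-[2-(2-methylbut-3-en-2-yloxy)-4-(pivaloyloxy)phenyl]chroman-4-one | COc1cc(OCC=C(C)C)c2c(c1)OC[C@@](O)(c1ccc(OC(=O)C(C)(C)C)cc1OC(C)(C)C=C)C2=O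
A5 | alternative 3 | (S)-5,4'-bis-O-(methoxymethyl) sophonorol F | COc1cc(OCOC)c2c(c1CC=C(C)C)OC[C@@](O)(c1ccc(OCOC)c(CC=C(C)C)c1OC)C2=O
A6 | alternative 3 | 4-methoxy-6-(methoxymethoxy)-3-(3-methylbut-2-en-1-yl)-2-{2-oxo-2-[2-methoxy-4-(methoxymethoxy)-3-(3-methylbut-2-en-1-yl)phenyl]ethoxy}benzaldehyde | COc1cc(OCOC)c(C=O)c(OCC(=O)c2ccc(OCOC)c(CC=C(C)C)c2OC)c1CC=C(C)C
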